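## The problem

Target 13 is umbelliferone etherified at O-7 with a fifteen-carbon chain that ends in a 4-hydroxy-2,2,4-trimethylcyclohexanone; the ring is numbered here C1 (CMe2), C2 (C=O), C3 and C4 (CH2), C5 (C(OH)CH3) and C6 (CH), and the chain C7–C11, with C9 the chain carbinol and C11 the OCH2 group. The skeletal difficulty is C6: a methine wedged between the fully substituted carbons C1 and C5 that also carries the chain, so the ring bonds C1–C6 and C5–C6 and the exocyclic bond C6–C7 must all be made in a crowded environment. Of the three stereocentres, C5 and C6 are neighbours (hydroxyl trans to the chain, methyl cis) and can be set together, whereas C9 lies across two methylene groups and can neither steer the ring nor be steered by it; it needs its own source of chirality. The functional groups limit the tactics: two tertiary alcohols that eliminate under strong acid, a ketone with an enolisable C3, and a coumarin whose lactone opens with hydroxide or alkoxide and whose carbonyl oxygen is a good Lewis base. One feature simplifies the problem: C5, C6, the C5 methyl and C7–C11 are the ten carbons of linalool, and with a formyl group on C5 in place of the hydroxyl the C5=C6 unit is an (E)-α-methyl enal, the prenyl end of linalool after allylic oxidation. What remains, C1–C4 with the ketone written as a silyl enol ether, is a 2-silyloxydiene with a dimethyl terminus, so a [4+2] cycloaddition forms C1–C6 and C4–C5 at once and turns the E geometry of the dienophile into the trans relation of oxygen and chain, provided the formyl carbon is later exchanged for oxygen with retention. The price is one sacrificed carbon and a cycloaddition that must join a fully substituted diene terminus to a β-alkyl enal carbon under catalyst control.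

## Retrosynthesis

**C11–O(aryl).** The aryl ether bond is cut first, giving triol ketone 11 and umbelliferone 12. Carrying the coumarin from the diol stage on would cost the same number of steps but would expose its Lewis-basic carbonyl to the cationic boron catalyst of the ring-forming step and its lactone to the peracid and methanolysis steps. Compound 11 has no chromophore and no base-labile group. The forward reaction only has to tell a primary alcohol from two tertiary ones, which a Mitsunobu etherification does.

**C5–O.** The C5–O bond is traced to a C5–CHO bond: 11 comes from formate 10 and this from keto aldehyde 9 by Baeyer–Villiger oxidation. The carbon that is lost is the one that activates the dienophile, so no extra step is needed to install it. An acetyl group in its place would compete with the C2 ketone for the peracid, and a carboxyl group would have to leave through a radical that forgets the configuration of C5. The forward reaction must oxidise the aldehyde in preference to a ketone flanked by a quaternary carbon and must proceed by alkyl rather than hydride migration.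

**Si–O bonds.** Keto aldehyde 9 is the fully desilylated form of cycloadduct 8. The C2 ketone is stored as the triisopropylsilyl enol ether in which the cycloaddition delivers it, and the C9 and C11 hydroxyls as tert-butyldimethylsilyl ethers. One treatment with HF cleaves all three; no stereocentre is α to a carbonyl group, so nothing can epimerise.

**C1–C6 and C4–C5 (key cut).** Opening the ring at these two bonds gives enal 5 and diene 7. This is the only Diels–Alder cut of the ring in which the CMe2 carbon is a diene terminus and an activating group sits on the dienophile. The neighbouring cuts (aldol at C5–C6, enolate alkylation at C1–C6, cation–olefin closure) make one ring bond at a time and leave C6–C7 or a stereocentre for later. The cut removes the ring and both ring stereocentres at once and leaves an acyclic enal whose only stereocentre is C9 and an achiral nine-carbon diene. The forward step must engage the hindered diene terminus at the β-carbon rather than at the formyl group, select one enal face (by a chiral oxazaborolidinium ion, since C9 is too remote to help or interfere), and run suprafacially.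

**Enal 5.** Enal 5 is the allylic oxidation product, through alcohol 4, of silyl ether 3; the bond changed is a C–H bond of the E methyl group. Building the enal by olefination of a nor-aldehyde would need an extra cleavage step, whereas SeO2 oxidation uses the prenyl group as it is and gives the E isomer by its mechanism. Compound 3 is the bis-silyl ether of diol 2, the anti-Markovnikov hydration product of the vinyl group of (R)-linalool 1. Linalool supplies C9 in the correct configuration and every carbon from C5 to C11. The forward reactions must hydroborate the monosubstituted olefin beside the trisubstituted one and silylate a tertiary alcohol.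

**Diene 7.** Diene 7 is the O-silylated enol of 4-methylpent-1-en-3-one 6. The ketone has a single α-hydrogen, so the position of the new double bond is not in question.

## Roads not taken

**Alternative 1:** Both ring oxygens are placed on a finished carbocycle. The cut removes the C2–O and C5–O bonds and leads to cyclohexadiene A1, whose side chain already holds C9 and ends in an allyl group as a masked C11. Singlet oxygen (O2, porphyrin sensitiser, visible light) would add across C2 and C5 on the face away from the C6 chain. Et3N would then open the endoperoxide by Kornblum–DeLaMare fragmentation; as C5 has no hydrogen, only C2–H can be removed, so hydroxy enone A2 is the only constitutional outcome.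
- Merits: no carbon is discarded, the 1,4-dioxygen pattern and the C5 configuration arise in one substrate-controlled operation, and the reaction type is well known.
- Weak points: A1 is the real problem. Its C6 stereocentre must first be made enantioselectively, it can isomerise by 1,5-hydrogen shift, and the C5 methyl offers allylic hydrogens for a competing ene reaction. Afterwards the C3=C4 bond must be reduced beside the terminal olefin, the allyl group degraded to C11, and C9 still needs its own source of asymmetry.
- Comparison: in precedent for the key step this road is better. The chosen plan offers instead that ring, both ring stereocentres and the whole carbon chain arise in one step from a chiral-pool dienophile, in roughly half the operations.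

**Alternative 2:** The C5–O bond is traced to a ring expansion. Reconnecting C5 to the carbonyl carbon C9 gives trans-hydrindanone A3, a Hajos–Parrish-type bicycle with the gem-dimethyl group and the C2 ketone (as dioxolane) in place. mCPBA/NaHCO3 would insert oxygen next to the quaternary carbon with retention and give the trans-fused δ-lactone A4, in which C7 and C8 are ring carbons and C9 is the carbonyl.
- Merits: every step is well-charted chemistry, the regiochemistry of oxygen insertion follows from migratory aptitude, and C5 and C6 come from one proline-catalysed annulation.
- Weak points: the trans ring fusion and the gem-dimethyl group each cost several steps, and oxidation levels must be adjusted in both rings. Decisively, C9 arrives as a lactone carbonyl, so its tertiary carbinol centre must be built by two successive additions far from any controlling element; the coumarin arm is then still to be attached.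
- Comparison: step by step this road is clearly safer and would be preferred if the cycloaddition could not be reduced to practice. The chosen plan offers instead eight steps in place of well over fifteen and a C9 centre bought with (R)-linalool 1.

**Alternative 3:** The ring is closed at C5–C6 by an aldol reaction. The cut gives the achiral ketoaldehyde A5. (S)-Proline would form the enamine of its aldehyde, whose α-carbon (C6) adds to the methyl ketone carbon (C5) in a 6-enolexo closure to give hydroxy aldehyde A6, with the formyl group as C7.
- Merits: the shortest entry to the ring, a cheap catalyst, C5 is born as the tertiary alcohol so no carbon is sacrificed, and ring and chain are joined late.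
- Weak points: ketone acceptors are poor partners in proline enolexo aldolisations, and A5 can enolise at C3 and at the methyl group as well. A6 is a β-hydroxy aldehyde prone to retro-aldol cleavage, dehydration and epimerisation at C6. Its formyl group sits between two quaternary carbons, so the C7–C8 bond to a C8–C11 fragment is the most hindered bond of that plan, and the fragment needs a separate asymmetric synthesis.
- Comparison: in atom economy and in length to the ring this road beats the chosen plan. The chosen plan offers instead that the C6–C7 bond is never made at the hindered centre, because it is already in the dienophile, and that C9 is not a separate problem.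

Key step: step 5

Remark on the catalyst: the sense of induction is taken from the accepted model for α-substituted enals bound to an oxazaborolidinium ion, which assigns the (R)-catalyst to the α-Si/β-Re face needed here; the antipodal catalyst is equally accessible.
Remark on supply: 4-methylpent-1-en-3-one 6 is taken as a stabilised catalogue compound.

## Route

Step 1
Reactants: 1 (R)-linalool
Product: 2 (3R)-3,7-dimethyloct-6-ene-1,3-diol
Conditions: 9-borabicyclo[3.3.1]nonane (9-BBN, 2.2 equiv), THF, 0 °C → rt; then NaOH, H2O2, 0 °C
Reagents that add atoms: hydrogen peroxide, OO
Why: Hydroboration–oxidation; 9-BBN adds to the monosubstituted vinyl group far faster than to the trisubstituted olefin and places boron on the terminal carbon, the first equivalent being consumed by the tertiary hydroxyl. The carbinol stereocentre is not touched.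

Step 2
Reactants: 2 (3R)-3,7-dimethyloct-6-ene-1,3-diol
Product: 3 (3R)-1,3-bis(tert-butyldimethylsilyloxy)-3,7-dimethyloct-6-ene
Conditions: TBSOTf (2.5 equiv), 2,6-lutidine, CH2Cl2, 0 °C → rt
Reagents that add atoms: tert-butyldimethylsilyl trifluoromethanesulfonate, CC(C)(C)[Si](C)(C)OS(=O)(=O)C(F)(F)F
Why: Silylation with a silyl triflate and a hindered pyridine base protects the primary and the tertiary alcohol in one operation. Both ethers tolerate the oxidation and the Lewis acid that follow and fall together in step 6.

Step 3
Reactants: 3 (3R)-1,3-bis(tert-butyldimethylsilyloxy)-3,7-dimethyloct-6-ene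
Product: 5 (2E,6R)-6,8-bis(tert-butyldimethylsilyloxy)-2,6-dimethyloct-2-enal, via allylic alcohol 4 (not isolated)
Conditions: SeO2 (0.5 equiv), t-BuOOH, CH2Cl2, rt; aqueous work-up; then MnO2, CH2Cl2, rt
Reagents that add atoms: selenium dioxide, O=[Se]=O; tert-butyl hydroperoxide, CC(C)(C)OO
Why: Catalytic SeO2 allylic oxidation (ene reaction, then [2,3]-sigmatropic shift) attacks the E methyl group of a gem-dimethyl olefin and keeps the E geometry. MnO2 oxidation of the crude mixture brings the remaining allylic alcohol 4 to the enal.

Step 4
Reactants: 6 4-methylpent-1-en-3-one
Product: 7 4-methyl-3-(triisopropylsilyloxy)penta-1,3-diene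
Conditions: TIPSOTf (1.1 equiv), Et3N, Et2O, 0 °C → rt; distillation
Reagents that add atoms: triisopropylsilyl trifluoromethanesulfonate, CC(C)[Si](C(C)C)(C(C)C)OS(=O)(=O)C(F)(F)F
Why: Soft enolisation (silyl triflate/amine) of the only α-hydrogen, the isopropyl methine, gives the cross-conjugated silyl dienol ether. The bulky silyl group makes the diene robust towards the acid catalyst of step 5.

Step 5
Reactants: 5 (2E,6R)-6,8-bis(tert-butyldimethylsilyloxy)-2,6-dimethyloct-2-enal; 7 4-methyl-3-(triisopropylsilyloxy)penta-1,3-diene
Product: 8 (1S,6S)-6-[(3R)-3,5-bis(tert-butyldimethylsilyloxy)-3-methylpentyl]-1,5,5-trimethyl-4-(triisopropylsilyloxy)cyclohex-3-ene-1-carbaldehyde (chain cis to the C5 methyl, trans to the formyl group)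
Conditions: (R)-3,3-diphenyl-1-(o-tolyl)tetrahydro-1H,3H-pyrrolo[1,2-c][1,3,2]oxazaborole (20 mol%), Tf2NH (17 mol%), 7 (3 equiv), CH2Cl2, −78 → −20 °C
Reagents that add atoms: none
Why: Proposed new method: the N-protonated oxazaborolidine binds the formyl oxygen of 5 (boron syn to the formyl hydrogen, which contacts the ring oxygen) and lowers the enal LUMO, so that the enol ether carbon of 7 (its CMe2 terminus) attacks the β-carbon C6 while the CH2 terminus closes on the α-carbon C5; the closest known reaction type is the oxazaborolidinium-catalysed Diels–Alder addition of 2-silyloxydienes to α-methyl enals, which has not been shown for a β-alkyl enal combined with a fully substituted diene terminus. The six-membered ring closes by intermolecular [4+2] cycloaddition, either concerted and strongly asynchronous (C1–C6 ahead of C4–C5) or, at the stepwise limit, by Mukaiyama–Michael addition followed by 6-(enolexo)-endo-trig collapse of the boron enolate onto the silyloxyallyl cation. The C5 stereocentre is set by the catalyst, whose aryl group lies against one face of the s-trans enal and leaves the α-Si/β-Re face open. The C6 stereocentre follows from suprafacial addition to the E olefin, which puts the chain cis to the C5 methyl and trans to the formyl group. Regiochemistry is secured by the silyloxy group, which makes the dimethyl-bearing terminus the nucleophilic one and pairs it with the electrophilic β-carbon; endo/exo selectivity is irrelevant because neither diene terminus becomes a stereocentre, and the remote C9 centre should not bias the outcome. The step needs facial selectivity and a chiral pathway that outruns any achiral silyl triflimide cycle, which is why the oxazaborolidine is kept in excess over Tf2NH, the triisopropylsilyl ether is used, and no competing Lewis base such as the coumarin is present.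

Step 6
Reactants: 8 (1S,6S)-6-[(3R)-3,5-bis(tert-butyldimethylsilyloxy)-3-methylpentyl]-1,5,5-trimethyl-4-(triisopropylsilyloxy)cyclohex-3-ene-1-carbaldehyde
Product: 9 (1S,2R)-2-[(3R)-3,5-dihydroxy-3-methylpentyl]-1,3,3-trimethyl-4-oxocyclohexane-1-carbaldehyde
Conditions: 48% aq. HF, MeCN, 0 °C → rt (plastic vessel)
Reagents that add atoms: none
Why: Acidic fluoride desilylation cleaves both silyl ethers and protodesilylates the enol ether to the C2 ketone. C5 is quaternary and C6 is not α to a carbonyl group, so no centre can epimerise; the change of the C6 descriptor is only a change of CIP priorities.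

Step 7
Reactants: 9 (1S,2R)-2-[(3R)-3,5-dihydroxy-3-methylpentyl]-1,3,3-trimethyl-4-oxocyclohexane-1-carbaldehyde
Product: 11 (3S,4S)-3-[(3R)-3,5-dihydroxy-3-methylpentyl]-4-hydroxy-2,2,4-trimethylcyclohexan-1-one, via formate 10 (not isolated)
Conditions: mCPBA (1.2 equiv), Na2HPO4, CH2Cl2, 0 °C; aq. Na2S2O3 work-up; then K2CO3, MeOH, 0 °C
Reagents that add atoms: 3-chloroperoxybenzoic acid, OOC(=O)c1cccc(Cl)c1
Why: Baeyer–Villiger oxidation; the peracid adds to the aldehyde faster than to the ketone flanked by the quaternary C1, and the tertiary carbon C5 migrates with retention to give formate 10. Mild methanolysis releases the C5 alcohol with the configuration set in step 5.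

Step 8
Reactants: 11 (3S,4S)-3-[(3R)-3,5-dihydroxy-3-methylpentyl]-4-hydroxy-2,2,4-trimethylcyclohexan-1-one; 12 umbelliferone (7-hydroxy-2H-chromen-2-one)
Product: 13 7-{[(3R)-3-hydroxy-5-[(1S,6S)-6-hydroxy-2,2,6-trimethyl-3-oxocyclohexyl]-3-methylpentyl]oxy}-2H-chromen-2-one
Conditions: PPh3, DIAD, THF, 0 °C → rt
Reagents that add atoms: none
Why: Mitsunobu etherification; only the primary alcohol forms an alkoxyphosphonium ion, which the acidic phenol displaces, while both tertiary alcohols and the ketone stay inert. No stereocentre takes part.

## Compound list

1 | (R)-linalool | CC(C)=CCC[C@@](C)(O)C=C | starting material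
2 | (3R)-3,7-dimethyloct-6-ene-1,3-diol | CC(C)=CCC[C@@](C)(O)CCO | intermediate
3 | (3R)-1,3-bis(tert-butyldimethylsilyloxy)-3,7-dimethyloct-6-ene | CC(C)=CCC[C@@](C)(O[Si](C)(C)C(C)(C)C)CCO[Si](C)(C)C(C)(C)C | intermediate
4 | (2E,6R)-6,8-bis(tert-butyldimethylsilyloxy)-2,6-dimethyloct-2-en-1-ol | OC/C(C)=C/CC[C@@](C)(O[Si](C)(C)C(C)(C)C)CCO[Si](C)(C)C(C)(C)C | intermediate
5 | (2E,6R)-6,8-bis(tert-butyldimethylsilyloxy)-2,6-dimethyloct-2-enal | O=C/C(C)=C/CC[C@@](C)(O[Si](C)(C)C(C)(C)C)CCO[Si](C)(C)C(C)(C)C | intermediate
6 | 4-methylpent-1-en-3-one | C=CC(=O)C(C)C | starting material
7 | 4-methyl-3-(triisopropylsilyloxy)penta-1,3-diene | C=CC(O[Si](C(C)C)(C(C)C)C(C)C)=C(C)C | intermediate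
8 | (1S,6S)-6-[(3R)-3,5-bis(tert-butyldimethylsilyloxy)-3-methylpentyl]-1,5,5-trimethyl-4-(triisopropylsilyloxy)cyclohex-3-ene-1-carbaldehyde | CC1(C)C(O[Si](C(C)C)(C(C)C)C(C)C)=CC[C@](C)(C=O)[C@H]1CC[C@@](C)(O[Si](C)(C)C(C)(C)C)CCO[Si](C)(C)C(C)(C)C | intermediate
9 | (1S,2R)-2-[(3R)-3,5-dihydroxy-3-methylpentyl]-1,3,3-trimethyl-4-oxocyclohexane-1-carbaldehyde | CC1(C)C(=O)CC[C@](C)(C=O)[C@H]1CC[C@@](C)(O)CCO | intermediate
10 | (1S,2S)-2-[(3R)-3,5-dihydroxy-3-methylpentyl]-1,3,3-trimethyl-4-oxocyclohexyl formate | CC1(C)C(=O)CC[C@](C)(OC=O)[C@H]1CC[C@@](C)(O)CCO | intermediate
11 | (3S,4S)-3-[(3R)-3,5-dihydroxy-3-methylpentyl]-4-hydroxy-2,2,4-trimethylcyclohexan-1-one | CC1(C)C(=O)CC[C@](C)(O)[C@H]1CC[C@@](C)(O)CCO | intermediate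
12 | umbelliferone (7-hydroxy-2H-chromen-2-one) | Oc1ccc2ccc(=O)oc2c1 | starting material
13 | 7-{[(3R)-3-hydroxy-5-[(1S,6S)-6-hydroxy-2,2,6-trimethyl-3-oxocyclohexyl]-3-methylpentyl]oxy}-2H-chromen-2-one | CC1(C)C(=O)CC[C@](C)(O)[C@H]1CC[C@@](C)(O)CCOc1ccc2ccc(=O)oc2c1 | target

## Step count and risks

Total: 8 steps. Longest linear sequence: 7 steps (1 → 2 → 3 → 5 → 8 → 9 → 11 → 13); step 4 is a one-step side branch to 7.

**Step 5 (key step, proposed new method).**
- What may go wrong: no turnover, because the fully substituted diene terminus cannot reach the β-carbon at temperatures the catalyst tolerates; 1,2-addition of the enol ether to the formyl group instead of conjugate attack; erosion of facial selectivity by an achiral silyl triflimide cycle; loss of the C5/C6 relationship if a stepwise zwitterion lives long enough to rotate about C5–C6.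
- Fallback (known chemistry; the gem-dimethyl group is no longer carried by the diene): it sets out from enal 5. The same catalyst with the unhindered 2-(triisopropylsilyloxy)buta-1,3-diene F1, made from but-3-en-2-one as in step 4, is the established pairing of an α-methyl enal with a parent 2-silyloxydiene and would give the des-dimethyl cycloadduct F2. Saegusa–Ito oxidation (Pd(OAc)2, O2, DMSO) would turn its enol ether into cyclohex-2-enone F3, in which C1 is the only enolisable position because C5 is quaternary. Baeyer–Villiger oxidation of the formyl group (mCPBA, Na2HPO4; the enone is inert) and methanolysis would give γ-hydroxy enone F4. Two rounds of LiN(i-Pr)2/MeI would install both C1 methyl groups to give gem-dimethyl hydroxy enone F5. Hydrogenation (H2, Pd/C, EtOAc) would give silylated ketol F6, and HF in MeCN brings the sequence back to the route at 11.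

**Step 7.**
- What may go wrong: over-oxidation by oxygen insertion at the C2 ketone, whose quaternary neighbour C1 also migrates well, once the aldehyde is consumed; or hydride instead of alkyl migration, giving the carboxylic acid.
- Fallback (the ring ketone is masked as a conjugated enone during the oxygen insertion): it sets out from cycloadduct 8. Saegusa–Ito oxidation (Pd(OAc)2, O2, DMSO) would give enone aldehyde F7, whose conjugated ketone does not undergo oxygen insertion under the conditions that convert the aldehyde. mCPBA followed by K2CO3/MeOH would give hydroxy enone F5, hydrogenation would give ketol F6, and HF in MeCN comes back to the route at 11.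

**Step 3.**
- What may go wrong: unselective or stalled allylic oxidation (attack at the allylic CH2 group, over-oxidation, partial loss of the primary silyl ether under the mildly acidic conditions).
- Fallback (olefination instead of C–H oxidation): it sets out from silyl ether 3. Ozonolysis (O3, CH2Cl2/MeOH, −78 °C; Me2S) would give aldehyde F8. Wittig reaction with the stabilised ylide 2-(triphenylphosphoranylidene)propanal (toluene, 80 °C) gives the E enal and comes back to the route at 5.

## Further compounds

F1 | step 5 | 2-(triisopropylsilyloxy)buta-1,3-diene | C=CC(=C)O[Si](C(C)C)(C(C)C)C(C)C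
F2 | step 5 | (1S,6S)-6-[(3R)-3,5-bis(tert-butyldimethylsilyloxy)-3-methylpentyl]-1-methyl-4-(triisopropylsilyloxy)cyclohex-3-ene-1-carbaldehyde | C1C(O[Si](C(C)C)(C(C)C)C(C)C)=CC[C@](C)(C=O)[C@H]1CC[C@@](C)(O[Si](C)(C)C(C)(C)C)CCO[Si](C)(C)C(C)(C)C
F3 | step 5 | (1R,6S)-6-[(3R)-3,5-bis(tert-butyldimethylsilyloxy)-3-methylpentyl]-1-methyl-4-oxocyclohex-2-ene-1-carbaldehyde | C1C(=O)C=C[C@](C)(C=O)[C@H]1CC[C@@](C)(O[Si](C)(C)C(C)(C)C)CCO[Si](C)(C)C(C)(C)C
F4 | step 5 | (4R,5S)-5-[(3R)-3,5-bis(tert-butyldimethylsilyloxy)-3-methylpentyl]-4-hydroxy-4-methylcyclohex-2-en-1-one | C1C(=O)C=C[C@](C)(O)[C@H]1CC[C@@](C)(O[Si](C)(C)C(C)(C)C)CCO[Si](C)(C)C(C)(C)C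
F5 | step 5 | (4S,5S)-5-[(3R)-3,5-bis(tert-butyldimethylsilyloxy)-3-methylpentyl]-4-hydroxy-4,6,6-trimethylcyclohex-2-en-1-one | CC1(C)C(=O)C=C[C@](C)(O)[C@H]1CC[C@@](C)(O[Si](C)(C)C(C)(C)C)CCO[Si](C)(C)C(C)(C)C
F6 | step 5 | (3S,4S)-3-[(3R)-3,5-bis(tert-butyldimethylsilyloxy)-3-methylpentyl]-4-hydroxy-2,2,4-trimethylcyclohexan-1-one | CC1(C)C(=O)CC[C@](C)(O)[C@H]1CC[C@@](C)(O[Si](C)(C)C(C)(C)C)CCO[Si](C)(C)C(C)(C)C
F7 | step 7 | (1S,6R)-6-[(3R)-3,5-bis(tert-butyldimethylsilyloxy)-3-methylpentyl]-1,5,5-trimethyl-4-oxocyclohex-2-ene-1-carbaldehyde | CC1(C)C(=O)C=C[C@](C)(C=O)[C@H]1CC[C@@](C)(O[Si](C)(C)C(C)(C)C)CCO[Si](C)(C)C(C)(C)C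
F8 | step 3 | (4R)-4,6-bis(tert-butyldimethylsilyloxy)-4-methylhexanal | O=CCC[C@@](C)(O[Si](C)(C)C(C)(C)C)CCO[Si](C)(C)C(C)(C)C
A1 | alternative 1 | 6-[(3R)-3-hydroxy-3-methylhex-5-en-1-yl]-1,5,5-trimethylcyclohexa-1,3-diene, ring methine configured as in 13 | C=CC[C@](C)(O)CC[C@@H]1C(C)=CC=CC1(C)C
A2 | alternative 1 | (4S,5S)-4-hydroxy-5-[(3R)-3-hydroxy-3-methylhex-5-en-1-yl]-4,6,6-trimethylcyclohex-2-en-1-one | C=CC[C@](C)(O)CC[C@@H]1[C@@](C)(O)C=CC(=O)C1(C)C
A3 | alternative 2 | trans-fused 4,4,7a-trimethylhexahydroindane-1,5-dione 5-(ethylene ketal) | CC1(C)C2(OCCO2)CC[C@]3(C)C(=O)CC[C@@H]13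
A4 | alternative 2 | trans-fused 5,5,8a-trimethylhexahydrochromane-2,6-dione 6-(ethylene ketal) (δ-lactone) | CC1(C)C2(OCCO2)CC[C@]3(C)OC(=O)CC[C@@H]13
A5 | alternative 3 | 3,3-dimethyl-4,7-dioxooctanal | O=CCC(C)(C)C(=O)CCC(C)=O
A6 | alternative 3 | (1S,2S)-2-hydroxy-2,6,6-trimethyl-5-oxocyclohexane-1-carbaldehyde | CC1(C)C(=O)CC[C@](C)(O)[C@H]1C=O
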